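The two ester C–O bonds are cut first, giving malonic acid and two molecules of labda-7,13E-dien-15-ol. In that alcohol the chain end C13(C16)=C14–C15–OH is an E-trisubstituted allylic alcohol with C16 and C15 cis. It is made in one flask from the terminal alkyne C13≡C14 of 15,16-dinorlabd-7-en-13-yne by zirconium-catalysed syn methylalumination and formaldehyde capture. This forms C13–C16 and C14–C15, while the trans-decalin (rings A/B) and its hindered C7=C8 alkene stay untouched. The alkyne is a hydrocarbon that needs no protecting group and comes from (+)-sclareolide, which supplies C5, C9 and C10.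

Key step: step 5

Assumption: the two terpenyl groups of the target are identical and belong to the normal labdane series (5α-H, 9α-H with C11 on the β face, 10β-CH3), the configuration of (+)-sclareolide. All six stereocentres therefore come from the chiral pool and the route only has to set the two E alkenes. Labdane numbering is used throughout, and every labdane-derived compound below has this configuration.

Step 1
Reactants: 1 (+)-sclareolide; 2 methanol
Product: 4 methyl 13,14,15,16-tetranorlabd-7-en-12-oate, via 13,14,15,16-tetranorlabd-7-en-12-oic acid 3 (not isolated)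
Conditions: conc. H2SO4, MeOH, rt, quenched (NaHCO3) as soon as 1 is consumed; chromatography on AgNO3–SiO2
Reagents that add atoms: methanol, CO
Why: In methanolic sulfuric acid the tertiary C8–O bond of the lactone ionises (AAL1) and the C8 cation loses the axial, unhindered 7α-proton (E1 elimination) to give acid 3, which Fischer esterification traps as 4 so that it cannot relactonise; the C8(17) and C8=C9 isomers expected as minor products of the same cation are removed on silver-nitrate silica, and C5, C9 and C10 are carried over unchanged from 1 because the reaction is stopped before re-protonation of the alkene sets in.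

Step 2
Reactants: 4 methyl 13,14,15,16-tetranorlabd-7-en-12-oate
Product: 5 13,14,15,16-tetranorlabd-7-en-12-ol
Conditions: LiAlH4, THF, 0 °C to rt; quench with Na2SO4·10H2O
Reagents that add atoms: none
Why: LiAlH4 reduction of an ester to the primary alcohol (hydride acyl substitution, then aldehyde reduction) does not touch the isolated trisubstituted alkene or any stereocentre, and the non-acidic work-up avoids acid-promoted addition of the new hydroxyl group to C8.

Step 3
Reactants: 5 13,14,15,16-tetranorlabd-7-en-12-ol; 6 p-toluenesulfonyl chloride
Product: 7 13,14,15,16-tetranorlabd-7-en-12-yl p-toluenesulfonate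
Conditions: TsCl, Et3N, DMAP (cat.), CH2Cl2, 0 °C to rt
Reagents that add atoms: p-toluenesulfonyl chloride, Cc1ccc(cc1)S(=O)(=O)Cl
Why: O-Sulfonylation of the unhindered primary alcohol under amine base with DMAP catalysis makes C12 electrophilic without acid and without an electrophilic halogen that could attack the C7=C8 alkene; no stereocentre is involved.

Step 4
Reactants: 7 13,14,15,16-tetranorlabd-7-en-12-yl p-toluenesulfonate; 8 lithium acetylide–ethylenediamine complex
Product: 9 15,16-dinorlabd-7-en-13-yne
Conditions: LiC≡CH·H2NCH2CH2NH2, DMSO, rt
Reagents that add atoms: lithium acetylide–ethylenediamine complex, [Li+].[C-]#C.NCCN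
Why: SN2 alkylation of lithium acetylide by the primary tosylate in dipolar aprotic DMSO forms the C12–C13 bond and gives the terminal alkyne directly, substitution being favoured over E2 at an unbranched primary carbon; the ring stereocentres are remote and unaffected.

Step 5
Reactants: 9 15,16-dinorlabd-7-en-13-yne; 10 trimethylaluminium; 11 formaldehyde (charged as paraformaldehyde)
Product: 14 labda-7,13E-dien-15-ol, via (E)-alkenyldimethylalane 12 (not isolated), via lithium (E)-alkenyl(butyl)dimethylalanate 13 (not isolated)
Conditions: AlMe3, Cp2ZrCl2 (0.25 equiv), CH2Cl2, 0 °C to rt; volatiles removed; n-BuLi, THF–hexane, −78 to 0 °C; (CH2O)n, 0 °C to rt; cold 1 M HCl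
Reagents that add atoms: trimethylaluminium, C[Al](C)C; formaldehyde, C=O
Why: Cp2ZrCl2 and AlMe3 form a Lewis-acid-activated methylzirconocene that adds its Me–Zr bond across C13≡C14 through a concerted four-centre syn transition state, methyl to the internal C13 and metal to the terminal C14, and Zr-to-Al transmetalation turns over the catalyst to leave alkenylalane 12 with C16 cis to aluminium. n-BuLi converts 12 into the more nucleophilic alanate 13, whose alkenyl–Al bond adds to formaldehyde with retention at C14, so C13–C16 and C14–C15 are formed in one flask and hydrolysis gives the E allylic alcohol 14. The closest known reaction type is the Negishi zirconium-catalysed methylalumination of terminal alkynes with hydroxymethylation of the derived alanate, a standard entry to E-isoprenoid allylic alcohols. No ring is closed and no stereocentre is created; the only stereo-element made is the E geometry of C13=C14, fixed by the syn addition and the retentive exchange of the C–Al bond for a C–C bond. The step needs regioselectivity (aluminium at C14), secured by the unsubstituted alkyne terminus against the alkyl-bearing C13, and chemoselectivity, secured because the only other π bond, the hindered trisubstituted C7=C8 alkene, does not carbometalate and the hydrocarbon substrate offers no acidic or Lewis-basic group.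

Step 6
Reactants: 14 labda-7,13E-dien-15-ol (2 equiv); 15 malonic acid
Product: 17 bis(labda-7,13E-dien-15-yl) malonate, via hydrogen labda-7,13E-dien-15-yl malonate 16 (not isolated)
Conditions: DCC (2.2 equiv), DMAP (cat.), CH2Cl2, 0 °C to rt
Reagents that add atoms: malonic acid, OC(=O)CC(=O)O
Why: Steglich esterification, in which DCC activates each carboxyl group of malonic acid in turn and DMAP transfers the acyl group to the primary allylic alcohol, runs without acid, so the allylic C15–O bond is not ionised and the E alkenes and the six ring stereocentres of the two halves are carried through unchanged.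

Compound list
1 | (+)-sclareolide (13,14,15,16-tetranorlabdan-12,8α-olide; 8β-CH3) | C[C@@]12CC[C@H]3C(C)(C)CCC[C@]3(C)[C@H]1CC(=O)O2 | starting material
2 | methanol | CO | starting material
3 | 13,14,15,16-tetranorlabd-7-en-12-oic acid | CC1=CC[C@H]2C(C)(C)CCC[C@]2(C)[C@H]1CC(=O)O | intermediate (not isolated)
4 | methyl 13,14,15,16-tetranorlabd-7-en-12-oate | CC1=CC[C@H]2C(C)(C)CCC[C@]2(C)[C@H]1CC(=O)OC | intermediate
5 | 13,14,15,16-tetranorlabd-7-en-12-ol | CC1=CC[C@H]2C(C)(C)CCC[C@]2(C)[C@H]1CCO | intermediate
6 | p-toluenesulfonyl chloride | Cc1ccc(cc1)S(=O)(=O)Cl | starting material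
7 | 13,14,15,16-tetranorlabd-7-en-12-yl p-toluenesulfonate | CC1=CC[C@H]2C(C)(C)CCC[C@]2(C)[C@H]1CCOS(=O)(=O)c1ccc(C)cc1 | intermediate
8 | lithium acetylide–ethylenediamine complex | [Li+].[C-]#C.NCCN | starting material
9 | 15,16-dinorlabd-7-en-13-yne | CC1=CC[C@H]2C(C)(C)CCC[C@]2(C)[C@H]1CCC#C | intermediate
10 | trimethylaluminium | C[Al](C)C | starting material
11 | formaldehyde (charged as paraformaldehyde) | C=O | starting material
12 | dimethyl[(13E)-15-norlabda-7,13-dien-14-yl]alane | CC1=CC[C@H]2C(C)(C)CCC[C@]2(C)[C@H]1CC/C(C)=C/[Al](C)C | intermediate (not isolated)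
13 | lithium butyldimethyl[(13E)-15-norlabda-7,13-dien-14-yl]alanate | CC1=CC[C@H]2C(C)(C)CCC[C@]2(C)[C@H]1CC/C(C)=C/[Al-](C)(C)CCCC.[Li+] | intermediate (not isolated)
14 | labda-7,13E-dien-15-ol | CC1=CC[C@H]2C(C)(C)CCC[C@]2(C)[C@H]1CC/C(C)=C/CO | intermediate
15 | malonic acid | OC(=O)CC(=O)O | starting material
16 | hydrogen labda-7,13E-dien-15-yl malonate | CC1=CC[C@H]2C(C)(C)CCC[C@]2(C)[C@H]1CC/C(C)=C/COC(=O)CC(=O)O | intermediate (not isolated)
17 | bis(labda-7,13E-dien-15-yl) malonate | CC1=CC[C@H]2C(C)(C)CCC[C@]2(C)[C@H]1CC/C(C)=C/COC(=O)CC(=O)OC/C=C(\C)CC[C@H]1C(C)=CC[C@H]2C(C)(C)CCC[C@]12C | target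

Total step count: 6
Longest linear sequence: 6 steps (1 to 17)

Steps most likely to fail

Step 1. Proton loss from the C8 cation may be poorly regioselective, with removal of a C17 proton or the C9 proton alongside the wanted 7α-proton. Longer acid contact may also let the alkene re-protonate and drift to the tetrasubstituted C8=C9 position, which would erase the C9 configuration. The fallback sets out from 1 and comes back at 4; it fixes the alkene position through an enol triflate and not through an elimination. Lactone 1 is saponified (KOH, MeOH, reflux) to potassium 8α-hydroxy-13,14,15,16-tetranorlabdan-12-oate F1, which is O-methylated without acidification (MeI, DMF) to methyl 8α-hydroxy-13,14,15,16-tetranorlabdan-12-oate F2. E2 dehydration of the equatorial C8 hydroxyl (SOCl2, pyridine, CH2Cl2, −78 °C), for which only the C17 hydrogens can be antiperiplanar, should give methyl 13,14,15,16-tetranorlabd-8(17)-en-12-oate F3. Ozonolysis (O3, CH2Cl2–MeOH, −78 °C; Me2S) gives methyl 8-oxo-13,14,15,16,17-pentanorlabdan-12-oate F4, in which C9 already holds its more stable equatorial side chain. Kinetic enolisation toward the C7 methylene and O-triflation (KHMDS, PhNTf2, THF, −78 °C) give methyl 8-(trifluoromethanesulfonyloxy)-13,14,15,16,17-pentanorlabd-7-en-12-oate F5. Iron-catalysed methyl cross-coupling (MeMgBr, Fe(acac)3, THF–NMP, −20 °C) then delivers 4 with the alkene locked at C7=C8.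

Step 5. The carbometalation may stall, the alkyne C–H may be metalated in competition, the addition may run with imperfect regiochemistry, or the alanate may be protonated before it meets the poorly soluble formaldehyde source. In each case the C14–C15 bond is not formed cleanly. The fallback sets out from 9 and comes back at 14; it builds the same E alkene by anti-hydroalumination of a propargylic alcohol and methyl cuprate coupling. Alkyne 9 is deprotonated and hydroxymethylated (n-BuLi, THF, −78 °C; (CH2O)n) to 16-norlabd-7-en-13-yn-15-ol F6. Hydroxyl-directed trans-hydroalumination and iodinolysis (Red-Al, THF, 0 °C; then I2, −78 °C) give (13Z)-13-iodo-16-norlabda-7,13-dien-15-ol F7, with iodine cis to C15. Coupling with Me2CuLi (Et2O, 0 °C) replaces iodine by methyl with retention and gives 14.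

Step 6. The double acylation may stop at the half-ester stage, and activated malonate may be lost through O-to-N acyl migration on the carbodiimide adduct or through ketene-type self-condensation. The fallback sets out from 14 and comes back at 17; it stages the two acylations. Alcohol 14 is heated with Meldrum's acid (toluene, 90 °C) to give the half-ester 16, here isolated, and 16 is coupled with a second equivalent of 14 (DCC, DMAP, CH2Cl2, 0 °C) to reach 17. Every compound on this way already stands in the list.

Further compounds
F1 | step 1 | potassium 8α-hydroxy-13,14,15,16-tetranorlabdan-12-oate | C[C@@]1(O)CC[C@H]2C(C)(C)CCC[C@]2(C)[C@H]1CC(=O)[O-].[K+]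
F2 | step 1 | methyl 8α-hydroxy-13,14,15,16-tetranorlabdan-12-oate | C[C@@]1(O)CC[C@H]2C(C)(C)CCC[C@]2(C)[C@H]1CC(=O)OC
F3 | step 1 | methyl 13,14,15,16-tetranorlabd-8(17)-en-12-oate | C=C1CC[C@H]2C(C)(C)CCC[C@]2(C)[C@H]1CC(=O)OC
F4 | step 1 | methyl 8-oxo-13,14,15,16,17-pentanorlabdan-12-oate | O=C1CC[C@H]2C(C)(C)CCC[C@]2(C)[C@H]1CC(=O)OC
F5 | step 1 | methyl 8-(trifluoromethanesulfonyloxy)-13,14,15,16,17-pentanorlabd-7-en-12-oate | O=S(=O)(OC1=CC[C@H]2C(C)(C)CCC[C@]2(C)[C@H]1CC(=O)OC)C(F)(F)F
F6 | step 5 | 16-norlabd-7-en-13-yn-15-ol | CC1=CC[C@H]2C(C)(C)CCC[C@]2(C)[C@H]1CCC#CCO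
F7 | step 5 | (13Z)-13-iodo-16-norlabda-7,13-dien-15-ol | CC1=CC[C@H]2C(C)(C)CCC[C@]2(C)[C@H]1CC/C(I)=C/CO
F0 | step 6 | none | none
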